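At early times the flask shows little: in west at 0.200 h the gap between L and D is 1.3 percentage points, and each reading scatters by 1 point. So I read the late times, where the excess (c_L − c_D)/(c_L + c_D) stands clear.

the same everywhere: G 19 mM (held)

| charge | D | L | J | remark | time |
|---|---|---|---|---|---|
| west | 0.10 M | 0.10 M | 5 mol% | run made earlier |  |
| south-east | 0.10 M | 0.10 M | 20 mol% | run made earlier |  |
| east | 0.15 M | 0.15 M | 10 mol% | run made earlier |  |
| winter | 0.10 M | 0.10 M | 10 mol% |  | 3.0 h |
| dawn | 0.10 M | 0.10 M | 10 mol% |  | 0.80 h |

| run | time / h | L / % | D / % |
|---|---|---|---|
| west | 0.200 | 48.9 | 47.6 |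
| west | 0.417 | 49.1 | 44.7 |
| west | 1.00 | 42.6 | 37.2 |
| west | 2.50 | 30.5 | 19.7 |
| south-east | 0.333 | 47.7 | 45.7 |
| south-east | 0.833 | 42.8 | 40.8 |
| south-east | 1.50 | 36.4 | 33.8 |
| south-east | 2.50 | 26.1 | 23.0 |
| east | 0.200 | 47.5 | 47.1 |
| east | 0.417 | 46.3 | 47.1 |
| east | 1.00 | 44.0 | 40.6 |
| east | 2.50 | 30.8 | 29.5 |

(standard deviation of a reading: 1 percentage point)

- E is single-handed; D and L are mirror images of each other, charged as a racemate, each of them at the stated concentration
- at the start none of E is dissolved
- the analysis behind the earlier runs scatters by 1 percentage point, standard deviation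
- on the list of suspects stand: E + D -> Q; E + L -> Z; D + J <-> L + J; Q <-> Z; G <-> E; 2 E -> X
- an excess is below zero if the other one leads
- the handed part of E does not stay in what it makes, so the products of the two hands are mirror images too

- which one finishes higher in excess of L over D among what is left of the two ("neither" within 2 percentage points) (winter / dawn / neither)
- excess of L over D among what is left of the two at the end, winter
- excess of L over D among what is left of the two at the end, dawn

This looks like a dynamic kinetic resolution: D falls below L, and J is suspected of turning one into the other.

At 2.50 h west holds an excess of 21.5% and south-east 6.31%. Winter's J lies between theirs, so these were my first bounds, from above and from below. South-east has 4.00 times the J of west, and west has 3.41 times the excess of south-east, so I took the late excess as inversely proportional to the loading of J. Scaled to 10 mol% under that assumption, they gave two estimates, no longer bounds, of 10.8% and 12.6%. Their mean, 11.7%, is the held excess, the late excess times the loading, divided by the loading wanted. That was my figure for winter, though its 3.0 h lies beyond those readings.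

Dawn stops at 0.80 h, so I bounded it by nearby readings: south-east at 0.833 h, with more J, gives 2.39%, and west at 1.00 h, with less J, gives 6.77%. Scaling the south-east reading gave me 4.78%, so I chose winter.

The forecast, inside both brackets, named winter, with 12% there and 6% for dawn, where “the excess has not fully relaxed”.

The flask gives winter: 11.7% against my 11.7%, and 4.98% for dawn.

    E + D → Q (k = 0.0250 /M/s)
    E + L → Z (k = 0.0100 /M/s)
    D + J ⇌ L + J, rate k3*[J]*[D] forward; the back reaction follows from the equilibrium constant (k = 0.0180 /M/s)
    Q ⇌ Z (k = 2.50 × 10⁻⁴ /s)
    G ⇌ E, rate k5*(csat - [E]) (kL = 8.30 × 10⁻⁴ /s)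
    2 E → X (k = 0.00490 /M/s)

Winter and dawn share every charge, so their gap is the difference in time: without it dawn stands at 11.7% instead of 4.98%. The relaxation half-life of D and L by J at winter's end, 0.535 h, is short against 3.0 h. Q into Z and 2 E into X make no difference to winter's excess. In a neighbour flask, winter with 25 mol% of J, the held excess gives 4.68%; the computed result is 5.17%.

(The numbers in the tables were computed for an exercise, and the scatter is random.)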